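**Plan**
- Unit 1 is the 7,4'-di-O-methyl half (plain locants); unit 2 is the naringenin half (double-primed locants). The last cuts are the three O–benzyl bonds and the chelated 5-O–methyl bond, then both C4 carbonyls (back to secondary alcohols), then the C4–O and C3–H bonds of unit 1 (back to the C3=C4 bond of a flav-3-ene).
- The central cut is C4–C4a plus O1–C2 of unit 1. Ring A of unit 1 has O1 on C8a, a free C8–H, oxygens on C5 and C7, and meets the pyran ring only at C4a/C8a, while C2 carries the 4-methoxyphenyl group and C3 the second flavanoid. That is symmetric 3,5-dimethoxyphenol (14) plus an α-substituted 4-methoxycinnamaldehyde (13).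
- 13 is cut at Cα=Cβ (aldol condensation with 12) and at C3''–CH2 (allylation); unit 2 is cut at C2''–aryl (conjugate arylation of chromone 3) and at O1''–C2''.
- Forward order: pyranone ring of unit 2 (step 1), C2'' aryl, C3'' two-carbon arm, enal, pyran ring of unit 1 (step 8), C4 oxygen, both ketones, free phenols. Unit 2 passes through step 8 as a 4-silyloxyflavan, so no enolisable 1,4-ketoaldehyde is present there.
- Stereochemistry: C2'' from the chiral bisphosphine complex of [Rh(OH)(cod)]2; C3'' by alkylation anti to the C2'' aryl group; C2 in the electrocyclisation under the influence of C3''/C4''; C3 by syn hydroboration anti to the C2 aryl group.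

Key step: step 8

Remark: the (S) antipode of the bisphosphine in step 2 is assumed to deliver the 2S flavanone (the (R) ligand is used if the sense is opposite), and 1 is taken as a purchasable compound.

**Step 1**
Reactants: 1 1-[2,4-bis(benzyloxy)-6-hydroxyphenyl]ethan-1-one
Product: 3 5,7-bis(benzyloxy)-4H-chromen-4-one, via enaminone 2 (not isolated)
Conditions: Me2NCH(OMe)2, toluene, 100 °C; then conc. HCl, CH2Cl2, rt
Reagents that add atoms: N,N-dimethylformamide dimethyl acetal, COC(OC)N(C)C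
Why: Enaminone formation from the methyl ketone, then acid-induced addition of the phenol to the enaminone with loss of dimethylamine, is the standard enaminone route to 3-unsubstituted chromones, and the benzyl ethers are inert.

**Step 2**
Reactants: 3 5,7-bis(benzyloxy)-4H-chromen-4-one; 4 [4-(benzyloxy)phenyl]boronic acid
Product: 5 (2S)-5,7-bis(benzyloxy)-2-[4-(benzyloxy)phenyl]chroman-4-one
Conditions: [Rh(OH)(cod)]2 (cod = cycloocta-1,5-diene, cat.), (S)-2,2'-bis[bis(3,4,5-trifluorophenyl)phosphino]-6,6'-dimethoxy-1,1'-biphenyl (cat.), toluene/H2O, 50 °C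
Reagents that add atoms: none
Why: Asymmetric 1,4-addition of an arylboronic acid (Hayashi–Miyaura reaction) is established for chromones with electron-poor bisphosphine complexes of [Rh(OH)(cod)]2 under base-free conditions that avoid ring opening; the ligand selects the enone face and sets C2 as S.

**Step 3**
Reactants: 5 (2S)-5,7-bis(benzyloxy)-2-[4-(benzyloxy)phenyl]chroman-4-one
Product: 7 (2S,3R)-3-allyl-5,7-bis(benzyloxy)-2-[4-(benzyloxy)phenyl]chroman-4-one, via lithium enolate 6 (not isolated)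
Conditions: LiN(SiMe3)2, THF, −78 °C; then allyl bromide, −78 → −40 °C
Reagents that add atoms: allyl bromide, C=CCBr
Why: Kinetic enolate formation at −78 °C (where β-elimination of the ring phenoxide is slow) and SN2 alkylation anti to the C2 aryl group should give the 2,3-trans ketone, which is also the thermodynamic epimer.

**Step 4**
Reactants: 7 (2S,3R)-3-allyl-5,7-bis(benzyloxy)-2-[4-(benzyloxy)phenyl]chroman-4-one
Product: 8 (2S,3S,4S)-3-allyl-5,7-bis(benzyloxy)-2-[4-(benzyloxy)phenyl]chroman-4-ol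
Conditions: NaBH4, THF/MeOH, 0 °C → rt
Reagents that add atoms: none
Why: Borohydride reduction of a flavanone delivers hydride axially and should give the equatorial 2,4-cis alcohol (4S); this centre is temporary (removed in step 11), and the reduction takes away the epimerisable, ring-opening-prone β-aryloxy ketone before the side chain is built.

**Step 5**
Reactants: 8 (2S,3S,4S)-3-allyl-5,7-bis(benzyloxy)-2-[4-(benzyloxy)phenyl]chroman-4-ol
Product: 9 (2S,3R,4S)-3-allyl-5,7-bis(benzyloxy)-2-[4-(benzyloxy)phenyl]-4-[(tert-butyldimethylsilyl)oxy]chroman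
Conditions: TBSOTf, 2,6-lutidine, CH2Cl2, −78 → 0 °C
Reagents that add atoms: tert-butyldimethylsilyl trifluoromethanesulfonate, CC(C)(C)[Si](C)(C)OS(=O)(=O)C(F)(F)F
Why: O-Silylation with a silyl triflate and a hindered pyridine base protects hindered secondary alcohols at low temperature before the electron-rich benzylic C–O bond can ionise, and the bulky silyl ether is the intended steering group for step 8.

**Step 6**
Reactants: 9 (2S,3R,4S)-3-allyl-5,7-bis(benzyloxy)-2-[4-(benzyloxy)phenyl]-4-[(tert-butyldimethylsilyl)oxy]chroman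
Product: 11 2-{(2S,3R,4S)-5,7-bis(benzyloxy)-2-[4-(benzyloxy)phenyl]-4-[(tert-butyldimethylsilyl)oxy]chroman-3-yl}acetaldehyde, via diol 10 (not isolated)
Conditions: OsO4 (cat.), NaIO4, 2,6-lutidine, 1,4-dioxane/H2O, rt
Reagents that add atoms: osmium tetroxide, O=[Os](=O)(=O)=O (catalytic oxygen carrier); sodium periodate NaIO4, [Na+].[O-]I(=O)(=O)=O (terminal oxidant that replenishes it)
Why: Lemieux–Johnson cleavage (dihydroxylation of the monosubstituted alkene, then periodate glycol cleavage under lutidine buffering) gives the aldehyde one carbon shorter without touching aryl ethers, the silyl ether or any stereocentre.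

**Step 7**
Reactants: 11 2-{(2S,3R,4S)-5,7-bis(benzyloxy)-2-[4-(benzyloxy)phenyl]-4-[(tert-butyldimethylsilyl)oxy]chroman-3-yl}acetaldehyde; 12 4-methoxybenzaldehyde
Product: 13 (E)-2-{(2S,3R,4S)-5,7-bis(benzyloxy)-2-[4-(benzyloxy)phenyl]-4-[(tert-butyldimethylsilyl)oxy]chroman-3-yl}-3-(4-methoxyphenyl)prop-2-enal
Conditions: pyrrolidine (cat.), PhCO2H (cat.), excess 12, CH2Cl2, rt → 40 °C
Reagents that add atoms: none
Why: Amine-catalysed crossed aldol condensation (the enamine of the α-unbranched aldehyde adds to the iminium ion of the non-enolisable aryl aldehyde, then elimination) should give the α-substituted cinnamaldehyde as the thermodynamic E isomer, with self-condensation held back by the β-branch and the excess of 12.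

**Step 8**
Reactants: 13 (E)-2-{(2S,3R,4S)-5,7-bis(benzyloxy)-2-[4-(benzyloxy)phenyl]-4-[(tert-butyldimethylsilyl)oxy]chroman-3-yl}-3-(4-methoxyphenyl)prop-2-enal; 14 3,5-dimethoxyphenol
Product: 17 (2R)-3-{(2S,3R,4S)-5,7-bis(benzyloxy)-2-[4-(benzyloxy)phenyl]-4-[(tert-butyldimethylsilyl)oxy]chroman-3-yl}-5,7-dimethoxy-2-(4-methoxyphenyl)-2H-chromene, via benzodioxaborin 15 (not isolated), via ortho-quinone methide 16 (not isolated)
Conditions: PhB(OH)2 (1.2 equiv), EtCO2H (0.3 equiv), toluene, reflux, Dean–Stark trap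
Reagents that add atoms: none
Why: PhB(OH)2 esterifies phenol 14 and binds the aldehyde of 13, and this boron tether delivers the carbonyl carbon to the ortho position (C4–C4a bond) to give benzodioxaborin 15, which on heating with the acid loses its phenylboron oxide unit to form ortho-quinone methide 16. 16 is a 1-oxatriene whose thermal disrotatory oxa-6π electrocyclisation forms O1–C2 and closes the six-membered pyran ring of unit 1 with return of aromaticity to ring A; the closest known reaction type is the boronic-acid-mediated condensation of phenols with α,β-unsaturated aldehydes to 2H-chromenes, applied here to an α-branched cinnamaldehyde. C2 is the only new stereocentre and is controlled by C3'': allylic 1,3-strain with the cis anisyl group holds the C3''–H bond in the triene plane, the C2'' and C4'' branches then cover opposite faces, and the bulky C4'' silyloxy branch (backed by the peri 5''-benzyloxy group) should send the rotating anisyl group to the C2'' face, which is the 2R chromene configuration that is named 2S in the target. Ortho instead of para C-alkylation is secured by the boron tether, and the choice between the two ortho sites is removed by the symmetry of 14. Because 2H-chromenes reopen to the quinone methide on heating, the C2 epimers can interconvert under the reaction conditions, so the outcome need not rest on the kinetic closure alone. Keeping C4'' as a silyl ether excludes an enolisable 1,4-ketoaldehyde (furan formation, C3'' epimerisation, retro-oxa-Michael opening) from this hot, acidic step.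

**Step 9**
Reactants: 17 (2R)-3-{(2S,3R,4S)-5,7-bis(benzyloxy)-2-[4-(benzyloxy)phenyl]-4-[(tert-butyldimethylsilyl)oxy]chroman-3-yl}-5,7-dimethoxy-2-(4-methoxyphenyl)-2H-chromene
Product: 19 (2S,3R,4R)-3-{(2S,3R,4S)-5,7-bis(benzyloxy)-2-[4-(benzyloxy)phenyl]-4-[(tert-butyldimethylsilyl)oxy]chroman-3-yl}-5,7-dimethoxy-2-(4-methoxyphenyl)chroman-4-ol, via alkylborane 18 (not isolated)
Conditions: BH3·THF, THF, 0 °C → rt; then aq. NaOH, H2O2, 0 °C → rt
Reagents that add atoms: hydrogen peroxide, OO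
Why: Hydroboration–oxidation of the trisubstituted flav-3-ene should place boron on the less substituted benzylic C4 and hydrogen on C3 in a syn addition from the face opposite the pseudoaxial C2 anisyl group, and oxidation with retention then gives the 2,3-cis-3,4-trans alcohol, which sets C3; no carbonyl group is present for borane to reduce.

**Step 10**
Reactants: 19 (2S,3R,4R)-3-{(2S,3R,4S)-5,7-bis(benzyloxy)-2-[4-(benzyloxy)phenyl]-4-[(tert-butyldimethylsilyl)oxy]chroman-3-yl}-5,7-dimethoxy-2-(4-methoxyphenyl)chroman-4-ol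
Product: 20 (2S,3R,4R)-3-{(2S,3S,4S)-5,7-bis(benzyloxy)-2-[4-(benzyloxy)phenyl]-4-hydroxychroman-3-yl}-5,7-dimethoxy-2-(4-methoxyphenyl)chroman-4-ol
Conditions: Bu4NF, THF, rt → 50 °C
Reagents that add atoms: none
Why: Fluoride-induced desilylation cleaves the Si–O bond under non-acidic conditions that do not ionise the two electron-rich benzylic alcohols, and it is placed before the oxidation so that no base meets the epimerisable cis ketone.

**Step 11**
Reactants: 20 (2S,3R,4R)-3-{(2S,3S,4S)-5,7-bis(benzyloxy)-2-[4-(benzyloxy)phenyl]-4-hydroxychroman-3-yl}-5,7-dimethoxy-2-(4-methoxyphenyl)chroman-4-ol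
Product: 21 (2S,3S)-3-{(2S,3R)-5,7-bis(benzyloxy)-2-[4-(benzyloxy)phenyl]-4-oxochroman-3-yl}-5,7-dimethoxy-2-(4-methoxyphenyl)chroman-4-one
Conditions: Dess–Martin periodinane, NaHCO3, CH2Cl2, 0 °C → rt
Reagents that add atoms: none
Why: Dess–Martin oxidation of both secondary benzylic alcohols under bicarbonate buffering should give the bis-flavanone without enolisation, so the cis C2/C3 relationship of unit 1 and the trans relationship of unit 2 are kept.

**Step 12**
Reactants: 21 (2S,3S)-3-{(2S,3R)-5,7-bis(benzyloxy)-2-[4-(benzyloxy)phenyl]-4-oxochroman-3-yl}-5,7-dimethoxy-2-(4-methoxyphenyl)chroman-4-one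
Product: 22 (2S,3S)-3-[(2S,3R)-5,7-dihydroxy-2-(4-hydroxyphenyl)-4-oxochroman-3-yl]-5-hydroxy-7-methoxy-2-(4-methoxyphenyl)chroman-4-one
Conditions: BCl3, C6HMe5, CH2Cl2, −78 → 0 °C; then aq. NaHCO3
Reagents that add atoms: none
Why: Lewis-acid ether cleavage with BCl3 and pentamethylbenzene as cation scavenger removes the three aryl benzyl groups at low temperature and, through the six-membered boron chelate with the C4 carbonyl, only the peri 5-methoxy group, while the non-chelated 7- and 4'-methoxy groups survive; a short time at or below 0 °C is chosen to avoid acid-induced epimerisation at C3.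

**Compound list**
1 | 1-[2,4-bis(benzyloxy)-6-hydroxyphenyl]ethan-1-one | CC(=O)c1c(O)cc(OCc2ccccc2)cc1OCc1ccccc1 | starting material
2 | (E)-1-[2,4-bis(benzyloxy)-6-hydroxyphenyl]-3-(dimethylamino)prop-2-en-1-one | CN(C)/C=C/C(=O)c1c(O)cc(OCc2ccccc2)cc1OCc1ccccc1 | intermediate
3 | 5,7-bis(benzyloxy)-4H-chromen-4-one | O=c1ccoc2cc(OCc3ccccc3)cc(OCc3ccccc3)c12 | intermediate
4 | [4-(benzyloxy)phenyl]boronic acid | OB(O)c1ccc(OCc2ccccc2)cc1 | starting material
5 | (2S)-5,7-bis(benzyloxy)-2-[4-(benzyloxy)phenyl]chroman-4-one | O=C1C[C@@H](c2ccc(OCc3ccccc3)cc2)Oc2cc(OCc3ccccc3)cc(OCc3ccccc3)c12 | intermediate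
6 | lithium enolate of 5: lithium (2S)-5,7-bis(benzyloxy)-2-[4-(benzyloxy)phenyl]-2H-chromen-4-olate | [Li+].[O-]C1=C[C@@H](c2ccc(OCc3ccccc3)cc2)Oc2cc(OCc3ccccc3)cc(OCc3ccccc3)c12 | intermediate
7 | (2S,3R)-3-allyl-5,7-bis(benzyloxy)-2-[4-(benzyloxy)phenyl]chroman-4-one (2,3-trans) | C=CC[C@H]1C(=O)c2c(OCc3ccccc3)cc(OCc3ccccc3)cc2O[C@@H]1c1ccc(OCc2ccccc2)cc1 | intermediate
8 | (2S,3S,4S)-3-allyl-5,7-bis(benzyloxy)-2-[4-(benzyloxy)phenyl]chroman-4-ol (2,3-trans, 2,4-cis) | C=CC[C@H]1[C@H](O)c2c(OCc3ccccc3)cc(OCc3ccccc3)cc2O[C@@H]1c1ccc(OCc2ccccc2)cc1 | intermediate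
9 | (2S,3R,4S)-3-allyl-5,7-bis(benzyloxy)-2-[4-(benzyloxy)phenyl]-4-[(tert-butyldimethylsilyl)oxy]chroman | C=CC[C@H]1[C@H](O[Si](C)(C)C(C)(C)C)c2c(OCc3ccccc3)cc(OCc3ccccc3)cc2O[C@@H]1c1ccc(OCc2ccccc2)cc1 | intermediate
10 | 3-{(2S,3R,4S)-5,7-bis(benzyloxy)-2-[4-(benzyloxy)phenyl]-4-[(tert-butyldimethylsilyl)oxy]chroman-3-yl}propane-1,2-diol (both epimers at the side-chain carbinol) | OCC(O)C[C@H]1[C@H](O[Si](C)(C)C(C)(C)C)c2c(OCc3ccccc3)cc(OCc3ccccc3)cc2O[C@@H]1c1ccc(OCc2ccccc2)cc1 | intermediate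
11 | 2-{(2S,3R,4S)-5,7-bis(benzyloxy)-2-[4-(benzyloxy)phenyl]-4-[(tert-butyldimethylsilyl)oxy]chroman-3-yl}acetaldehyde | O=CC[C@H]1[C@H](O[Si](C)(C)C(C)(C)C)c2c(OCc3ccccc3)cc(OCc3ccccc3)cc2O[C@@H]1c1ccc(OCc2ccccc2)cc1 | intermediate
12 | 4-methoxybenzaldehyde | COc1ccc(C=O)cc1 | starting material
13 | (E)-2-{(2S,3R,4S)-5,7-bis(benzyloxy)-2-[4-(benzyloxy)phenyl]-4-[(tert-butyldimethylsilyl)oxy]chroman-3-yl}-3-(4-methoxyphenyl)prop-2-enal | O=C/C(=C/c1ccc(OC)cc1)[C@H]1[C@H](O[Si](C)(C)C(C)(C)C)c2c(OCc3ccccc3)cc(OCc3ccccc3)cc2O[C@@H]1c1ccc(OCc2ccccc2)cc1 | intermediate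
14 | 3,5-dimethoxyphenol | COc1cc(O)cc(OC)c1 | starting material
15 | benzodioxaborin: 4-{(E)-1-[(2S,3R,4S)-5,7-bis(benzyloxy)-2-[4-(benzyloxy)phenyl]-4-[(tert-butyldimethylsilyl)oxy]chroman-3-yl]-2-(4-methoxyphenyl)ethenyl}-5,7-dimethoxy-2-phenyl-4H-1,3,2-benzodioxaborinine (either configuration at C4) | COc1cc(OC)c2c(c1)OB(c1ccccc1)OC2/C(=C/c1ccc(OC)cc1)[C@H]1[C@H](O[Si](C)(C)C(C)(C)C)c2c(OCc3ccccc3)cc(OCc3ccccc3)cc2O[C@@H]1c1ccc(OCc2ccccc2)cc1 | intermediate
16 | ortho-quinone methide: 6-{2-[(2S,3R,4S)-5,7-bis(benzyloxy)-2-[4-(benzyloxy)phenyl]-4-[(tert-butyldimethylsilyl)oxy]chroman-3-yl]-3-(4-methoxyphenyl)prop-2-en-1-ylidene}-3,5-dimethoxycyclohexa-2,4-dien-1-one (vinyl group syn to C=O; anisyl cis to the chromanyl group) | O=C1C=C(OC)C=C(OC)/C1=C/C(=C/c1ccc(OC)cc1)[C@H]1[C@H](O[Si](C)(C)C(C)(C)C)c2c(OCc3ccccc3)cc(OCc3ccccc3)cc2O[C@@H]1c1ccc(OCc2ccccc2)cc1 | intermediate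
17 | (2R)-3-{(2S,3R,4S)-5,7-bis(benzyloxy)-2-[4-(benzyloxy)phenyl]-4-[(tert-butyldimethylsilyl)oxy]chroman-3-yl}-5,7-dimethoxy-2-(4-methoxyphenyl)-2H-chromene | COc1ccc([C@H]2Oc3cc(OC)cc(OC)c3C=C2[C@H]2[C@H](O[Si](C)(C)C(C)(C)C)c3c(OCc4ccccc4)cc(OCc4ccccc4)cc3O[C@@H]2c2ccc(OCc3ccccc3)cc2)cc1 | intermediate
18 | alkylborane: C4-boryl flavan from 17 (BH2 on C4 and the new H on C3 cis to each other and anti to the C2 aryl group) | COc1ccc([C@H]2Oc3cc(OC)cc(OC)c3[C@H](B)[C@H]2[C@H]2[C@H](O[Si](C)(C)C(C)(C)C)c3c(OCc4ccccc4)cc(OCc4ccccc4)cc3O[C@@H]2c2ccc(OCc3ccccc3)cc2)cc1 | intermediate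
19 | (2S,3R,4R)-3-{(2S,3R,4S)-5,7-bis(benzyloxy)-2-[4-(benzyloxy)phenyl]-4-[(tert-butyldimethylsilyl)oxy]chroman-3-yl}-5,7-dimethoxy-2-(4-methoxyphenyl)chroman-4-ol (2,3-cis, 3,4-trans in unit 1) | COc1ccc([C@H]2Oc3cc(OC)cc(OC)c3[C@H](O)[C@H]2[C@H]2[C@H](O[Si](C)(C)C(C)(C)C)c3c(OCc4ccccc4)cc(OCc4ccccc4)cc3O[C@@H]2c2ccc(OCc3ccccc3)cc2)cc1 | intermediate
20 | (2S,3R,4R)-3-{(2S,3S,4S)-5,7-bis(benzyloxy)-2-[4-(benzyloxy)phenyl]-4-hydroxychroman-3-yl}-5,7-dimethoxy-2-(4-methoxyphenyl)chroman-4-ol | COc1ccc([C@H]2Oc3cc(OC)cc(OC)c3[C@H](O)[C@H]2[C@H]2[C@H](O)c3c(OCc4ccccc4)cc(OCc4ccccc4)cc3O[C@@H]2c2ccc(OCc3ccccc3)cc2)cc1 | intermediate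
21 | (2S,3S)-3-{(2S,3R)-5,7-bis(benzyloxy)-2-[4-(benzyloxy)phenyl]-4-oxochroman-3-yl}-5,7-dimethoxy-2-(4-methoxyphenyl)chroman-4-one | COc1ccc([C@H]2Oc3cc(OC)cc(OC)c3C(=O)[C@H]2[C@H]2C(=O)c3c(OCc4ccccc4)cc(OCc4ccccc4)cc3O[C@@H]2c2ccc(OCc3ccccc3)cc2)cc1 | intermediate
22 | (2S,3S)-3-[(2S,3R)-5,7-dihydroxy-2-(4-hydroxyphenyl)-4-oxochroman-3-yl]-5-hydroxy-7-methoxy-2-(4-methoxyphenyl)chroman-4-one (CNP0279849.1; unit 1 cis, unit 2 trans) | COc1ccc([C@H]2Oc3cc(OC)cc(O)c3C(=O)[C@H]2[C@H]2C(=O)c3c(O)cc(O)cc3O[C@@H]2c2ccc(O)cc2)cc1 | target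

**Step count**
Total: 12 steps. Longest linear sequence: 12 steps (1 → 22); 4, 12 and 14 enter as purchased partners in steps 2, 7 and 8.

**Steps most likely to fail**

1. Step 8. The disrotatory closure may show poor facial selectivity, because the 1,3-induction from C3'' is weak, and a large share of the C2 epimer may form. The fallback sets out from 13 (with 14) and comes back at 17. The annulation is run as described and the chromene epimers are separated. The C2-epimeric chromene F1 is then irradiated at 365 nm in toluene at room temperature. The known photochromic electrocyclic ring opening of 2H-chromenes regenerates ortho-quinone methide 16, which recloses thermally in the dark. Repeated separation and irradiation should funnel the material into 17, so that C2 is corrected after bond formation instead of relying on induction during it.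

2. Step 9. Boron may add at C3 instead of C4, driven by the electron-rich ring A, or the shielded trisubstituted alkene may react too slowly. The fallback sets out from 17 and comes back at 19. Homogeneous hydrogenation with [Ir(cod)(PCy3)(py)]PF6 (py = pyridine) under H2 in CH2Cl2 leaves benzyl ethers intact and should add hydrogen anti to the C2 aryl group to give the 2,3-cis flavan F2. DDQ in wet CH2Cl2 then performs the known benzylic C4 oxidation of 5,7-dialkoxyflavans, with water adding anti to the C3 substituent to give 19; the C4 configuration is in any case removed in step 11.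

3. Step 3. The lithium enolate may undergo β-elimination of the ring phenoxide, which opens the ring to the chalcone and loses the C2 configuration, before it is alkylated. The fallback sets out from 5 and comes back at 7. Soft enolisation with Me3SiOTf and Et3N in CH2Cl2 at 0 °C gives the trimethylsilyl enol ether F3 without a free enolate. Tsuji allylation with allyl methyl carbonate, Pd2(dba)3 and dppe (dba = dibenzylideneacetone, dppe = 1,2-bis(diphenylphosphino)ethane; a zerovalent palladium π-allyl process) in THF then forms the C3–allyl bond anti to the C2 aryl group and gives 7.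

**Further compounds**
F1 | step 8 | C2 epimer of 17: (2S)-3-{(2S,3R,4S)-5,7-bis(benzyloxy)-2-[4-(benzyloxy)phenyl]-4-[(tert-butyldimethylsilyl)oxy]chroman-3-yl}-5,7-dimethoxy-2-(4-methoxyphenyl)-2H-chromene | COc1ccc([C@@H]2Oc3cc(OC)cc(OC)c3C=C2[C@H]2[C@H](O[Si](C)(C)C(C)(C)C)c3c(OCc4ccccc4)cc(OCc4ccccc4)cc3O[C@@H]2c2ccc(OCc3ccccc3)cc2)cc1
F2 | step 9 | (2S,3S)-3-{(2S,3R,4S)-5,7-bis(benzyloxy)-2-[4-(benzyloxy)phenyl]-4-[(tert-butyldimethylsilyl)oxy]chroman-3-yl}-5,7-dimethoxy-2-(4-methoxyphenyl)chroman (2,3-cis flavan) | COc1ccc([C@H]2Oc3cc(OC)cc(OC)c3C[C@H]2[C@H]2[C@H](O[Si](C)(C)C(C)(C)C)c3c(OCc4ccccc4)cc(OCc4ccccc4)cc3O[C@@H]2c2ccc(OCc3ccccc3)cc2)cc1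
F3 | step 3 | (2S)-5,7-bis(benzyloxy)-2-[4-(benzyloxy)phenyl]-4-[(trimethylsilyl)oxy]-2H-chromene | C[Si](C)(C)OC1=C[C@@H](c2ccc(OCc3ccccc3)cc2)Oc2cc(OCc3ccccc3)cc(OCc3ccccc3)c12
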